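**Plan**
- Numbering: C1 is the lactone carbonyl carbon, C2–C30 are the twenty-nine CH2 groups, and C30 is bonded to the ring oxygen.
- Retrosynthesis: C28–H is traced back to a C28–S xanthate helper; then the ring bond C29–C30 is cut, which opens the ring to an S-(acyloxymethyl) xanthate of nonacos-28-enoic acid. Next C30–S and O–C30 are cut (xanthate salt; chloromethyl chlorosulfate supplies C30), then the chain bonds C12–C13 and C18–C19.
- Forward: C11 bromoalkene + C6 dibromide give a C17 bromoalkene; this plus a C12 bromo acid gives the C29 ω-alkenoic acid. The acid is converted to its chloromethyl ester and then the xanthate; the only ring (31-membered) is closed by radical C–C bond formation, and C–S is finally reduced to C–H.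
- Enabling feature: C30 sits on the ring oxygen of the 31-membered lactone, so it is an acyloxymethyl carbon. It can be carried at the formaldehyde oxidation level as an O,S-acetal and homolysed to an oxygen-stabilised radical, while C29 and C28 are plain CH2 groups that a terminal alkene can supply.
- Stereochemistry: the target has no stereocentre and no C=C. The one stereocentre made on the way (C28–S) is racemic and is erased in step 6.

Key step: step 5

Remark: the target is read as the achiral 31-membered lactone of 30-hydroxytriacontanoic acid (C30H58O2: one carbonyl carbon, twenty-nine CH2 groups, one ring oxygen).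

**Route**

Step 1
Reactants: 1 11-bromoundec-1-ene; 2 1,6-dibromohexane
Product: 4 17-bromoheptadec-1-ene, via undec-10-en-1-ylmagnesium bromide 3 (not isolated)
Conditions: 1, Mg, THF, 40 °C; then added slowly to 2 (3 equiv), Li2CuCl4 (2 mol %), THF, −10 °C to rt
Reagents that add atoms: none
Why: Kochi-type Li2CuCl4-catalysed sp3–sp3 cross-coupling of a primary Grignard reagent with a primary bromide should join C18–C19, the excess of 2 holding the reaction at the mono-coupling stage while the terminal alkene is inert.

Step 2
Reactants: 4 17-bromoheptadec-1-ene; 5 12-bromododecanoic acid
Product: 8 nonacos-28-enoic acid, via heptadec-16-en-1-ylmagnesium bromide 6 (not isolated), via chloromagnesium 12-bromododecanoate 7 (not isolated)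
Conditions: 4, Mg, THF, 45 °C; 5, MeMgCl (1.0 equiv), THF, −20 °C; combined, Li2CuCl4 (3 mol %), −20 °C to rt; aq HCl
Reagents that add atoms: none
Why: The same copper-catalysed Grignard cross-coupling (Kochi coupling) applied to the magnesium salt of an ω-bromo acid should join C12–C13 without protecting-group steps, because the carboxylate is too poor an electrophile to be attacked at low temperature.

Step 3
Reactants: 8 nonacos-28-enoic acid
Product: 9 chloromethyl nonacos-28-enoate
Conditions: ClCH2OSO2Cl (1.2 equiv), NaHCO3 (4 equiv), Bu4NHSO4 (0.1 equiv), CH2Cl2/H2O, rt
Reagents that add atoms: chloromethyl chlorosulfate, ClCOS(=O)(=O)Cl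
Why: Phase-transfer O-alkylation (SN2) of the carboxylate should occur at the CH2 of the reagent with loss of chlorosulfate, the better leaving group, so that the C–Cl bond is kept and C30 is installed at the formaldehyde oxidation level.

Step 4
Reactants: 9 chloromethyl nonacos-28-enoate
Product: 10 O-ethyl S-[(nonacos-28-enoyloxy)methyl] dithiocarbonate
Conditions: KSC(S)OEt (1.1 equiv), acetone/THF, 0 °C to rt
Reagents that add atoms: potassium O-ethyl xanthate, CCOC(=S)[S-].[K+]
Why: SN2 displacement of the activated α-acyloxy chloride by the soft sulfur nucleophile should give the S-(acyloxymethyl) xanthate, the radical precursor, in preference to attack at the ester carbonyl.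

Step 5
Reactants: 10 O-ethyl S-[(nonacos-28-enoyloxy)methyl] dithiocarbonate
Product: 11 O-ethyl S-(2-oxo-1-oxacyclohentriacontan-29-yl) dithiocarbonate (racemic; the xanthate sits on chain carbon C28)
Conditions: dilauroyl peroxide (0.3 equiv, in portions), degassed 1,2-dichloroethane (0.002 M), reflux
Reagents that add atoms: none
Why: Proposed new method: undecyl radicals from the peroxide add to the C=S of 10 and release the acyloxymethyl radical RCO2CH2•, which is stabilised by the lone pair of the ester oxygen; this radical attacks the unsubstituted terminus (C29) of the remote CH2=CH group, and the resulting secondary C28 radical takes the xanthate group from another molecule of 10, which carries the chain and makes the step an isomerisation that keeps every atom of 10. The closest known reaction types are the intermolecular degenerative xanthate-transfer addition of heteroatom-substituted alkyl xanthates to unactivated terminal alkenes and the Kharasch-type atom-transfer radical macrocyclisation of ω-alkenyl trichloroacetates to macrolactones; neither has been shown for an acyloxymethyl radical closing a ring of this size, hence the label. The 31-membered ring closes in the 31-endo-trig mode. The new stereocentre at C28 is formed without control as a racemate, which is harmless because step 6 replaces C–S by C–H. The step needs regioselectivity for endo attack at the CH2 terminus over 30-exo attack at C28, which the monosubstituted alkene secures because radicals add at its unsubstituted carbon to give the secondary radical. It also needs ring closure to outrun intermolecular addition, which is secured by the high dilution, the strain-free (CH2)26 tether and the reversible storage of the radical as xanthate in the absence of any hydrogen donor.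

Step 6
Reactants: 11 O-ethyl S-(2-oxo-1-oxacyclohentriacontan-29-yl) dithiocarbonate
Product: 12 1-oxacyclohentriacontan-2-one (triacontan-30-olide, CNP0336030.0)
Conditions: (Me3Si)3SiH (1.5 equiv), AIBN (0.2 equiv), toluene, 85 °C
Reagents that add atoms: none
Why: Radical chain reduction of the secondary xanthate (Barton–McCombie-type C–S homolysis by a silyl radical, then hydrogen transfer from Si–H) should remove the helper group and its stereocentre while the lactone stays untouched.

**Compound list**
1 | 11-bromoundec-1-ene | C=CCCCCCCCCCBr | starting material
2 | 1,6-dibromohexane | BrCCCCCCBr | starting material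
3 | undec-10-en-1-ylmagnesium bromide | C=CCCCCCCCCC[Mg]Br | intermediate
4 | 17-bromoheptadec-1-ene | C=CCCCCCCCCCCCCCCCBr | intermediate
5 | 12-bromododecanoic acid | OC(=O)CCCCCCCCCCCBr | starting material
6 | heptadec-16-en-1-ylmagnesium bromide | C=CCCCCCCCCCCCCCCC[Mg]Br | intermediate
7 | chloromagnesium 12-bromododecanoate | BrCCCCCCCCCCCC(=O)O[Mg]Cl | intermediate
8 | nonacos-28-enoic acid | C=CCCCCCCCCCCCCCCCCCCCCCCCCCCC(=O)O | intermediate
9 | chloromethyl nonacos-28-enoate | C=CCCCCCCCCCCCCCCCCCCCCCCCCCCC(=O)OCCl | intermediate
10 | O-ethyl S-[(nonacos-28-enoyloxy)methyl] dithiocarbonate | C=CCCCCCCCCCCCCCCCCCCCCCCCCCCC(=O)OCSC(=S)OCC | intermediate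
11 | O-ethyl S-(2-oxo-1-oxacyclohentriacontan-29-yl) dithiocarbonate, racemic | O=C1CCCCCCCCCCCCCCCCCCCCCCCCCCC(SC(=S)OCC)CCO1 | intermediate
12 | 1-oxacyclohentriacontan-2-one (triacontan-30-olide) | O=C1CCCCCCCCCCCCCCCCCCCCCCCCCCCCCO1 | target

**Step count**
Total steps: 6. Longest linear sequence: 6 steps (1 to 12).

**Steps most likely to fail**

Step 5 (bears the label). The slow 31-endo closure may be outrun by hydrogen abstraction from the solvent, which would end the chain as the methyl ester, by radical–radical termination at the low chain efficiency imposed by high dilution, or by intermolecular addition leading to oligomers. The fallback sets out from 8. Fischer esterification with allyl alcohol (TsOH cat., toluene, Dean–Stark) should give allyl nonacos-28-enoate F1. Ring-closing metathesis (second-generation Grubbs catalyst, RuCl2(=CHPh)(H2IMes)(PCy3), 5 mol %, CH2Cl2, 0.002 M, reflux) should then close the 31-membered ring at a C28=C29 double bond with loss of ethylene, giving 1-oxacyclohentriacont-29-en-2-one F2 as an E/Z mixture. Hydrogenation (H2, Pd/C, EtOAc, rt) should return to the route at 12.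

Step 2. The long-chain Grignard reagent may homocouple or be quenched, and the poorly soluble magnesium carboxylate may couple sluggishly. The fallback sets out from 4 and 5 and swaps to a palladium-catalysed alkyl–alkyl Negishi coupling on a protected ester. Acid 5 is esterified (MeOH, H2SO4 cat., reflux) to methyl 12-bromododecanoate F3. Bromide 4 is converted by zinc insertion (Zn dust, LiCl, THF, 50 °C) into heptadec-16-en-1-ylzinc bromide F4. Coupling (Pd2(dba)3, PCyp3, N-methylimidazole, THF/NMP, 80 °C) should give methyl nonacos-28-enoate F5. Saponification (LiOH, THF/MeOH/H2O, then aq HCl) comes back at 8.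

Step 1. The Grignard reagent may couple at both ends of the dibromide, and removal of the excess dibromide and of the diene may be laborious. The fallback sets out from 1 and replaces the symmetrical partner by a differentiated one. 6-Bromohexan-1-ol is deprotonated with MeMgCl (THF, −20 °C) to chloromagnesium 6-bromohexan-1-olate F6. This is coupled with Grignard reagent 3 (made from 1 as before; Li2CuCl4 cat., THF, −10 °C to rt; aq HCl) to give heptadec-16-en-1-ol F7. An Appel reaction (CBr4, PPh3, CH2Cl2, 0 °C) comes back at 4.

Further compounds
F1 | step 5 | allyl nonacos-28-enoate | C=CCCCCCCCCCCCCCCCCCCCCCCCCCCCC(=O)OCC=C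
F2 | step 5 | 1-oxacyclohentriacont-29-en-2-one (E/Z mixture) | O=C1CCCCCCCCCCCCCCCCCCCCCCCCCCC=CCO1
F3 | step 2 | methyl 12-bromododecanoate | COC(=O)CCCCCCCCCCCBr
F4 | step 2 | heptadec-16-en-1-ylzinc bromide | C=CCCCCCCCCCCCCCCC[Zn]Br
F5 | step 2 | methyl nonacos-28-enoate | C=CCCCCCCCCCCCCCCCCCCCCCCCCCCCC(=O)OC
F6 | step 1 | chloromagnesium 6-bromohexan-1-olate | BrCCCCCCO[Mg]Cl
F7 | step 1 | heptadec-16-en-1-ol | C=CCCCCCCCCCCCCCCCO
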